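## The problem

The target is a bicyclo[3.3.1]nonane-2,4,9-trione of the type B acylphloroglucinol family. Ring A (C1–C2–C3–C4–C5–C9) is an enolised 2,4-dione with the 3,4-dihydroxybenzoyl group on C3. Ring B (C5–C6–C7–C8–C1–C9) holds the gem-dimethyl carbon C8 and the stereogenic C7, and the two rings share the bridging ketone C9. Both bridgeheads are quaternary. C1 (prenyl) sits between C2, C9 and CMe2. C5 carries a lavandulyl group, a β-branched chain that is a poor electrophile for a hindered bridgehead carbanion, so it should enter before the bicycle exists.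

There are five stereocentres. C1 and C5 are tied together by the bicycle, so one event can set both. C7 carries its chain endo (cis to the C2–C4 bridge), and the bicycle can control it because reagents reach C7 only from the exo face. The carbinol carbon of the 2,3-dihydroxy-3-methylbutyl chain and the lavandulyl methine are remote, so they need reagent or auxiliary control and cannot steer the core.

The enolised acyl-trione next to prenyl and isopropenyl groups cyclises to pyrans under acid, the catechol is oxidation-prone, and the non-enolisable β-dicarbonyl array can undergo retro-Claisen cleavage. Three isolated C=C bonds rule out hydrogenation, ozonolysis and unselective electrophilic oxidation at every stage.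

The enabling feature is that ring A can be drawn as a 1,5-dimethoxycyclohexa-1,4-diene. In that form C5 is a prochiral quaternary carbon between two enol ethers (C4=C3 and C9=C1), and C1 is the nucleophilic β-carbon of the C9 enol ether. A carbenoid at C8, tethered to C5 through C6–C7, reaches exactly the C9=C1 bond, and the C9 methoxy group then supplies the push to open the cyclopropane.

## Retrosynthesis

Abbreviation used throughout: Lav = (2R)-5-methyl-2-(prop-1-en-2-yl)hex-4-en-1-yl (the lavandulyl group; the same spatial arrangement is called S in free lavandulol).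

**End game (35 ⇐ 34 ⇐ 33 ⇐ 29).** The last bonds cut are C1–prenyl and C3–aroyl, followed by all protecting groups. In vinylogous ester 29 the vinylic C3–H is the kinetically most acidic site, so the aroyl group (from acid chloride 32) goes on first, giving 33. It then blocks C3 while the hindered bridgehead C1–H, now flanked by C2=O and C9=O, is lithiated and prenylated to 34. The reverse order would need a separate blocking group on C3. All protecting groups in 34 (methyl enol ether, cyclic carbonate, two aryl silyl ethers) fall to hydroxide in one operation, so 35 never meets acid.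

**C2 oxygen (29 ⇐ 28).** The C2 carbonyl is cut back to the allylic methylene of enol ether 28. Carrying a third ring oxygen through the dearomatisation would be the alternative, but an allylic methoxy group would not survive dissolving-metal conditions. The forward reaction must oxidise the C–H bonds activated by the enol ether and leave the lavandulyl allylic positions alone.

**C7 side chain (28 ⇐ 26 ⇐ 25 ⇐ 23 ⇐ 20 + 22).** The C7–CH2 bond is cut. In diketone 19 only the C7 carbonyl can enolise (C9 is flanked by C5 and bridgehead C1), so enol triflate 20 addresses C7 with certainty. A nucleophilic addition would instead have to choose between two hindered ketones. Coupling 20 with the enolate of silyloxy ketone 22 brings in all five chain carbons as 23. The C7 hydrogen is then delivered by conjugate reduction of the conjugated isomer 24; this is the only way to saturate one C=C beside three others. The carbinol in 26 comes from a reagent-controlled ketone reduction of 25, and the diol is masked as the base-labile carbonate 28.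

**C8 methyl groups (19 ⇐ 18 ⇐ 17).** Without help, C6 and C8 would compete in enolate methylation of a 7,9-dione. A sulfonyl group on C8 in 17 solves this. It makes C8–H the most acidic proton for the first methylation (18). Its reductive cleavage then releases the C7=C8 enolate regiospecifically for the second (19).

**Key disconnection (17 ⇐ 16 ⇐ 15).** The C1–C8 bond is cut, with the C9 ketone returned to an enol ether. Diazo ketosulfone 15 has one stereocentre and a flat, symmetric ring. Carbene addition to C9=C1 gives methoxycyclopropane 16, and heterolysis of its C8–C9 bond leaves 17. This single event closes ring B and sets C1 and C5. The forward reaction needs a catalyst that picks one of the two diastereotopic enol ethers, and it must leave the C4 enol ether intact.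

**Carbene precursor (15 ⇐ 14 ⇐ 12 ⇐ 11 ⇐ 9).** The diazo group comes by diazo transfer to β-keto sulfone 14. 14 is the acylation product of lithiated methyl phenyl sulfone 13 with ester 12. 12 is the one-carbon homologue of acid 9 by way of diazoketone 11. Hydroboration-based homologations are excluded by the isopropenyl group, and enol-ether-based ones by the two ring enol ethers.

**Quaternary C5 and the lavandulyl unit (9 ⇐ 8 + 7; 7 ⇐ 6 ⇐ 5 ⇐ 3 ⇐ 1 + 2, 4).** Reductive alkylation of 2,6-dimethoxybenzoic acid 8 with iodide 7 forms the C5–CH2 bond on a planar dianion, where a sluggish β-branched electrophile is still acceptable. The target needs the lavandulyl configuration of (S)-lavandulol 6, the antipode of the natural alcohol. It is therefore made by auxiliary-controlled deconjugative prenylation of imide 3 (from oxazolidinone 1 and acid chloride 2) with prenyl bromide 4, followed by reductive removal of the auxiliary from 5.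

## Roads not taken

**Alternative 1: transannular Claisen closure of a cyclooctanedione.** The cut is C5–C9. The dianion of cyclooctane-2,4-dione A1, which carries the C1 methyl ester, would attack the ester through C5 and give the enolised trione A2, closing rings A and B at once.
- Merits: A2 already holds both bridgehead substituents, the gem-dimethyl group and the protected C7 chain. It needs no bridgehead alkylation, no C2 oxidation and no C8 methylation, and in those respects it is better than the chosen plan.
- Weak points: A1 is an eight-membered ring with three stereocentres in 1,3,5-relationship, one of them quaternary, and nothing in a flexible medium ring controls their relative configuration. The closure joins a tertiary carbanion bearing the β-branched lavandulyl chain to a neopentyl ester. The new β-dicarbonyl unit in A2 (C4/C9 across quaternary C5) cannot be deprotonated, so nothing pulls the equilibrium away from retro-Claisen opening.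
- Comparison: the chosen plan makes quaternary C5 by an irreversible alkylation and sets C1/C5 by catalyst control on an easily made precursor. It pays with a longer end game.

**Alternative 2: oxidative 1,2-shift of a hydrindanol.** The cut is C5–C6. Trivalent iodine would activate the diketone of the cis-fused cyclopentanol A3 at C5, and C6 would migrate from C9 to C5. This expands the cyclopentane into ring B and unveils the C9 ketone in A4.
- Merits: cis-hydrindanes are easy to assemble with stereocontrol, and C1, C7 and C8 would be settled before the skeleton forms. This is better than the late C7 and C8 work of the chosen plan.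
- Weak points: A4 has hydrogen on C5, so the lavandulyl group would have to be put on a bridgehead carbanion with a β-branched primary halide, which is the poorest type of electrophile for that reaction. The iodine reagent must also attack C5 and not the more acidic C3 between the two carbonyls. C6 must migrate in preference to quaternary C1, which is normally the better migrating group.
- Comparison: the chosen plan sets against the earlier C7/C8 control of this road that its hardest C–C bond (C5–lavandulyl) is made at the aromatic stage, and that geometry alone dictates which bond forms in the ring-closing step.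

**Alternative 3: decarboxylative radical 6-exo-dig closure.** The cut is C6–C7. The C6 radical from the acetic acid arm of cyclohexenedione A5 would add to the β-carbon of the ynone on C1 and give A6, with ring B closed and an exocyclic enone at C7.
- Merits: in late-stage economy this road is at least as good as the chosen one. Both bridgeheads, the gem-dimethyl group and the vinylogous ester are in place. The C7 chain arrives conjugated by construction, so the isomerisation problem of step 16 does not arise.
- Weak points: A5 needs two quaternary stereocentres (C1 and C5) set cis on one ring, in a defined relation to the lavandulyl centre, by separate alkylations with no controlling element. The primary neopentyl radical must add to an alkyne carbon attached to quaternary C8, and it can also attack the isopropenyl group of its own lavandulyl chain (6-endo). C7 would still need a stereoselective conjugate reduction.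
- Comparison: against the shorter finish of A6, the chosen plan offers one catalyst-controlled event for C1 and C5 and a precursor whose only stereocentre is bought with an auxiliary.

Key step: step 10

Assumptions:
- The ligand antipode that turns 15 into 17 and not into its C1,C5-diastereomer has to be fixed in the first run; the (S,S)-ligand is written. Because the lavandulyl centre is already enantiopure, the minor product is a diastereomer and can be removed.
- 17 and 18 are carried as mixtures at C8, a centre that ends as CMe2.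

## Route

Step 1
Reactants: 1 (S)-4-benzyloxazolidin-2-one; 2 3-methylbut-2-enoyl chloride
Product: 3 (S)-4-benzyl-3-(3-methylbut-2-enoyl)oxazolidin-2-one
Conditions: n-BuLi, THF, −78 °C; then 2, −78 → 0 °C
Reagents that add atoms: none
Why: N-acylation of the lithiated oxazolidinone with an acid chloride is the standard entry to auxiliary-bound acyl units.

Step 2
Reactants: 3; 4 prenyl bromide (1-bromo-3-methylbut-2-ene)
Product: 5 (S)-4-benzyl-3-[(2S)-5-methyl-2-(prop-1-en-2-yl)hex-4-enoyl]oxazolidin-2-one
Conditions: NaHMDS, THF, −78 °C; then 4, −78 → −30 °C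
Reagents that add atoms: none
Why: γ-Deprotonation gives the chelated Z-dienolate, which is alkylated at the α-carbon on the face away from the benzyl group (auxiliary-controlled deconjugative alkylation). This sets the lavandulyl stereocentre.

Step 3
Reactants: 5
Product: 6 (S)-lavandulol [(2S)-5-methyl-2-(prop-1-en-2-yl)hex-4-en-1-ol]
Conditions: LiBH4, MeOH (1 equiv), THF, 0 °C
Reagents that add atoms: none
Why: Reductive cleavage of the imide returns the auxiliary and the primary alcohol without touching the alkenes or the α-centre.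

Step 4
Reactants: 6
Product: 7 (S)-lavandulyl iodide [(5S)-6-iodo-2-methyl-5-(prop-1-en-2-yl)hex-2-ene]
Conditions: I2, PPh3, imidazole, CH2Cl2, 0 °C → rt
Reagents that add atoms: iodine, II
Why: Appel iodination of a primary alcohol proceeds under neutral conditions and does not involve the stereocentre.

Step 5
Reactants: 8 2,6-dimethoxybenzoic acid; 7
Product: 9 1-Lav-2,6-dimethoxycyclohexa-2,5-diene-1-carboxylic acid
Conditions: Li (3 equiv), NH3(l)/THF, −78 °C; then 7, −78 → −33 °C; NH4Cl; NaH2PO4 (aq) to pH 5 at 0 °C, used at once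
Reagents that add atoms: none
Why: Birch reductive alkylation: the 1,4-dihydrobenzoate dianion is alkylated at C1, giving the quaternary carbon between two enol ethers. The lavandulyl alkenes are inert to the dissolving metal.

Step 6
Reactants: 9
Product: 11 2-diazo-1-(1-Lav-2,6-dimethoxycyclohexa-2,5-dien-1-yl)ethan-1-one, via acid chloride 10 (not isolated)
Conditions: 1-chloro-N,N,2-trimethylprop-1-en-1-amine, CH2Cl2, 0 °C; then CH2N2, Et3N, Et2O, 0 °C → rt
Reagents that add atoms: diazomethane, C=[N+]=[N-]; 1-chloro-N,N,2-trimethylprop-1-en-1-amine, CC(C)=C(Cl)N(C)C (chlorine of 10 only)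
Why: The chloro-enamine forms the acid chloride without liberating HCl, which protects the enol ethers. Acylation of diazomethane with Et3N as acid scavenger gives the diazoketone (first half of the Arndt–Eistert homologation).

Step 7
Reactants: 11
Product: 12 methyl 2-(1-Lav-2,6-dimethoxycyclohexa-2,5-dien-1-yl)acetate
Conditions: PhCO2Ag (0.1 equiv), Et3N, MeOH/THF, rt, dark
Reagents that add atoms: methanol, CO
Why: Silver-promoted Wolff rearrangement with migration of the quaternary carbon; methanol traps the ketene. The diazomethane carbon becomes C6 and the old carboxyl carbon becomes C7.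

Step 8
Reactants: 12; 13 methyl phenyl sulfone
Product: 14 1-(1-Lav-2,6-dimethoxycyclohexa-2,5-dien-1-yl)-3-(phenylsulfonyl)propan-2-one
Conditions: 13 (2.2 equiv), n-BuLi (2.1 equiv), THF, −78 → 0 °C; then 12, 0 °C → rt; NH4Cl (aq)
Reagents that add atoms: none
Why: Claisen-type acylation of the α-sulfonyl carbanion by the ester. The second equivalent of carbanion deprotonates the β-keto sulfone and drives the reaction.

Step 9
Reactants: 14
Product: 15 1-diazo-3-(1-Lav-2,6-dimethoxycyclohexa-2,5-dien-1-yl)-1-(phenylsulfonyl)propan-2-one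
Conditions: 4-acetamidobenzenesulfonyl azide, Et3N, MeCN, 0 °C → rt
Reagents that add atoms: 4-acetamidobenzenesulfonyl azide, CC(=O)Nc1ccc(cc1)S(=O)(=O)N=[N+]=[N-]
Why: Regitz diazo transfer to the doubly activated methylene of a β-keto sulfone needs only an amine base, which the enol ethers tolerate.

Step 10
Reactants: 15
Product: 17 (1S,5R)-4-methoxy-5-Lav-8-(phenylsulfonyl)bicyclo[3.3.1]non-3-ene-7,9-dione (C8 epimers), via methoxycyclopropane 16 (not isolated)
Conditions: (CuOTf)2·C6H6 (5 mol %), 2,2′-(propane-2,2-diyl)bis[(4S)-4-isopropyl-4,5-dihydrooxazole] (12 mol %), toluene, 50 °C, slow addition of 15; then THF/pH 7 phosphate buffer, rt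
Reagents that add atoms: water, O
Why: Monovalent copper bound to the bis(oxazoline) decomposes the diazo group to an electrophilic copper carbene at C8, which adds to the electron-rich C9=C1 enol ether on the face of C5 that carries the C6–C7 tether and gives 16. The closest known reaction type is the catalytic asymmetric intramolecular cyclopropanation of α-diazo-β-keto sulfones with CuOTf and bis(oxazoline) ligands, including desymmetrisation of cyclohexadienes. The carbene addition closes a five-membered ring (C5–C6–C7–C8–C9) fused to the cyclopropane; heterolysis of the shared C8–C9 bond then leaves the six-membered ring B (C5–C6–C7–C8–C1–C9), so the net result is attack of C1 on the carbene carbon. The opening is driven by the C9 methoxy donor, the ketone and sulfone acceptors on C8 and the release of ring strain. The resulting C9 oxocarbenium ion is hydrolysed by neutral water to the ketone while the carbanion at C8 takes up the proton. C5 and C1 are set together by the catalyst's choice between the two diastereotopic enol ethers. The cis ring fusion fixes C1 relative to C5, and C8 is left epimeric. The step needs chemoselectivity over the lavandulyl alkenes and over C–H insertion; this is secured by the proximity and nucleophilicity of the enol ether. It also needs survival of the C4 enol ether, which is secured by the acid-free hydrolysis.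

Step 11
Reactants: 17
Product: 18 (1S,5R)-4-methoxy-8-methyl-5-Lav-8-(phenylsulfonyl)bicyclo[3.3.1]non-3-ene-7,9-dione (C8 epimers)
Conditions: Cs2CO3, MeI, DMF, 0 °C → rt
Reagents that add atoms: iodomethane, CI
Why: C-alkylation of a β-keto sulfone: C8–H is far more acidic than the C6 protons, so the first methyl group goes to C8 only.

Step 12
Reactants: 18
Product: 19 (1R,5R)-4-methoxy-8,8-dimethyl-5-Lav-bicyclo[3.3.1]non-3-ene-7,9-dione
Conditions: LiC10H8 (lithium naphthalenide, 2.2 equiv), THF, −78 °C; then MeI, HMPA, −78 → −20 °C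
Reagents that add atoms: iodomethane, CI
Why: Two-electron reductive cleavage of the α-sulfonyl ketone gives the C7=C8 lithium enolate regiospecifically; in situ C-methylation (reductive alkylation) completes the gem-dimethyl group. The α-sulfonyl ketone is much more easily reduced than the C9 ketone.

Step 13
Reactants: 19
Product: 20 (1R,5R)-4-methoxy-8,8-dimethyl-5-Lav-9-oxobicyclo[3.3.1]nona-3,6-dien-7-yl trifluoromethanesulfonate
Conditions: KHMDS, THF, −78 °C; PhNTf2, −78 → 0 °C
Reagents that add atoms: N-phenylbis(trifluoromethanesulfonimide), O=S(=O)(N(c1ccccc1)S(=O)(=O)C(F)(F)F)C(F)(F)F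
Why: Only C6 carries enolisable hydrogen (C8 is quaternary and C9 has a bridgehead and a quaternary neighbour), so enolate triflation marks C7 and leaves C9 untouched.

Step 14
Reactants: 21 3-hydroxy-3-methylbutan-2-one
Product: 22 3-methyl-3-(triethylsilyloxy)butan-2-one
Conditions: Et3SiOTf, 2,6-lutidine, CH2Cl2, −78 → 0 °C
Reagents that add atoms: triethylsilyl trifluoromethanesulfonate, CC[Si](CC)(CC)OS(=O)(=O)C(F)(F)F
Why: Silylation of a tertiary alcohol with the silyl triflate and a hindered pyridine base is faster than enol silylation of the ketone at low temperature.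

Step 15
Reactants: 20; 22
Product: 23 1-[(1R,5R)-4-methoxy-8,8-dimethyl-5-Lav-9-oxobicyclo[3.3.1]nona-3,6-dien-7-yl]-3-methyl-3-(triethylsilyloxy)butan-2-one
Conditions: 22, LiHMDS (2.5 equiv), THF, −78 → 0 °C; then 20, Pd2(dba)3 (2.5 mol %), XPhos (10 mol %), THF, 50 °C; NH4Cl (aq)
Reagents that add atoms: none
Why: Ketone α-alkenylation catalysed by zerovalent palladium: oxidative addition of the enol triflate, transmetalation with the methyl-ketone enolate (22 can enolise on one side only) and reductive elimination form the C7–CH2 bond.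

Step 16
Reactants: 23
Product: 25 1-[(1R,5R,7S)-4-methoxy-8,8-dimethyl-5-Lav-9-oxobicyclo[3.3.1]non-3-en-7-yl]-3-methyl-3-(triethylsilyloxy)butan-2-one, via exocyclic enone 24 (not isolated)
Conditions: DBU (0.3 equiv), toluene, 40 °C; then [(Ph3P)CuH]6 (5 mol %), PhMe2SiH, t-BuOH, rt, DBU left in
Reagents that add atoms: none
Why: DBU equilibrates the β,γ-unsaturated ketone with its conjugated isomer 24 through the dienol, and copper hydride conjugate reduction consumes only 24, so the equilibrium is drained. The isolated alkenes, the enol ether and the hindered C9 ketone are not substrates for the copper hydride. Hydride reaches C7 from the open exo face (the endo face lies against the C2–C4 bridge), which places the chain endo.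

Step 17
Reactants: 25
Product: 26 (2S)-1-[(1R,5R,7S)-4-methoxy-8,8-dimethyl-5-Lav-9-oxobicyclo[3.3.1]non-3-en-7-yl]-3-methyl-3-(triethylsilyloxy)butan-2-ol
Conditions: (R)-2-methyl-CBS-oxazaborolidine (0.5 equiv), catecholborane, toluene, −78 °C; MeOH; NaOH (aq) wash
Reagents that add atoms: none
Why: Corey–Bakshi–Shibata reduction: the catalyst differentiates the quaternary silyloxy carbon (large) from the CH2 group (small) and sets the S carbinol under reagent control. Catecholborane at −78 °C does not hydroborate the alkenes, and the shielded C9 ketone is expected to react far more slowly.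

Step 18
Reactants: 26
Product: 28 (1R,5R,7S)-7-{[(4S)-5,5-dimethyl-2-oxo-1,3-dioxolan-4-yl]methyl}-4-methoxy-8,8-dimethyl-5-Lav-bicyclo[3.3.1]non-3-en-9-one, via diol 27 (not isolated)
Conditions: Bu4NF, THF, 0 °C → rt; aqueous work-up; then 1,1′-carbonyldiimidazole, DMAP (cat.), toluene, 60 °C
Reagents that add atoms: 1,1′-carbonyldiimidazole, O=C(n1ccnc1)n1ccnc1
Why: Fluoride desilylation followed by carbonylation of the 1,2-diol gives a five-membered carbonate. It is stable to hindered lithium amides and to oxidation, and base removes it at the end.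

Step 19
Reactants: 28
Product: 29 (1S,5R,7S)-7-{[(4S)-5,5-dimethyl-2-oxo-1,3-dioxolan-4-yl]methyl}-4-methoxy-8,8-dimethyl-5-Lav-bicyclo[3.3.1]non-3-ene-2,9-dione
Conditions: Rh2(cap)4 (cap = caprolactamate, 1 mol %), t-BuOOH (5.5 M in decane), K2CO3, CH2Cl2, rt
Reagents that add atoms: tert-butyl hydroperoxide, CC(C)(C)OO
Why: Allylic oxidation by tert-butylperoxyl radicals: hydrogen abstraction is fastest at C2, where the allyl radical is stabilised by the enol ether oxygen. The mixed peroxide collapses to the ketone and gives the vinylogous ester.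

Step 20
Reactants: 30 3,4-dihydroxybenzoic acid
Product: 31 tert-butyldimethylsilyl 3,4-bis(tert-butyldimethylsilyloxy)benzoate
Conditions: t-BuMe2SiCl, imidazole, DMF, rt
Reagents that add atoms: tert-butyldimethylsilyl chloride, CC(C)(C)[Si](C)(C)Cl
Why: Exhaustive silylation of both phenols and the acid gives a single, distillable derivative.

Step 21
Reactants: 31
Product: 32 3,4-bis(tert-butyldimethylsilyloxy)benzoyl chloride
Conditions: (COCl)2, DMF (cat.), CH2Cl2, 0 °C → rt
Reagents that add atoms: oxalyl chloride, O=C(Cl)C(=O)Cl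
Why: Silyl esters are converted directly into acid chlorides by oxalyl chloride/DMF under neutral conditions, and the aryl silyl ethers survive.

Step 22
Reactants: 29; 32
Product: 33 (1R,5R,7S)-3-[3,4-bis(tert-butyldimethylsilyloxy)benzoyl]-7-{[(4S)-5,5-dimethyl-2-oxo-1,3-dioxolan-4-yl]methyl}-4-methoxy-8,8-dimethyl-5-Lav-bicyclo[3.3.1]non-3-ene-2,9-dione
Conditions: LiTMP (from 2,2,6,6-tetramethylpiperidine and n-BuLi), THF, −78 °C; then 32, −78 → −40 °C
Reagents that add atoms: none
Why: Lithiation of the vinylogous ester at C3, the kinetically most acidic position (the hindered bridgehead C1–H reacts more slowly), then C-acylation with the aroyl chloride. This is the established way to acylate C3 of these bicyclic enol ethers.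

Step 23
Reactants: 33; 4
Product: 34 (1R,5R,7S)-3-[3,4-bis(tert-butyldimethylsilyloxy)benzoyl]-7-{[(4S)-5,5-dimethyl-2-oxo-1,3-dioxolan-4-yl]methyl}-4-methoxy-8,8-dimethyl-1-(3-methylbut-2-en-1-yl)-5-Lav-bicyclo[3.3.1]non-3-ene-2,9-dione
Conditions: LiTMP, THF, −78 → −40 °C; then 4, −78 → 0 °C
Reagents that add atoms: none
Why: With C3 occupied, the only acidic hydrogen left is the bridgehead C1–H between C2=O and C9=O. Bridgehead lithiation and alkylation with an allylic bromide is the standard bridgehead substitution of these cores and necessarily proceeds with retention.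

Step 24
Reactants: 34
Product: 35 (1R,5R,7S)-3-(3,4-dihydroxybenzoyl)-7-[(2S)-2,3-dihydroxy-3-methylbutyl]-4-hydroxy-8,8-dimethyl-1-(3-methylbut-2-en-1-yl)-5-Lav-bicyclo[3.3.1]non-3-ene-2,9-dione (CNP0286757.2)
Conditions: LiOH·H2O, 1,4-dioxane/H2O, degassed, 90 °C; then NaH2PO4 (aq) to pH 5
Reagents that add atoms: lithium hydroxide, [Li+].[OH-] (its oxygen ends on C4 if the enol ether is cleaved by addition–elimination)
Why: Hydroxide cleaves the vinylogous methyl ester, hydrolyses the cyclic carbonate and removes both aryl silyl ethers in one basic operation. No acid is used, so the enol cannot cyclise onto the prenyl or isopropenyl groups.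

## Compound list

1 | (S)-4-benzyloxazolidin-2-one | O=C1N[C@@H](Cc2ccccc2)CO1 | starting material
2 | 3-methylbut-2-enoyl chloride | CC(C)=CC(=O)Cl | starting material
3 | (S)-4-benzyl-3-(3-methylbut-2-enoyl)oxazolidin-2-one | CC(C)=CC(=O)N1[C@@H](Cc2ccccc2)COC1=O | intermediate
4 | prenyl bromide | CC(C)=CCBr | starting material
5 | (S)-4-benzyl-3-[(2S)-5-methyl-2-(prop-1-en-2-yl)hex-4-enoyl]oxazolidin-2-one | C=C(C)[C@H](CC=C(C)C)C(=O)N1[C@@H](Cc2ccccc2)COC1=O | intermediate
6 | (S)-lavandulol | C=C(C)[C@H](CC=C(C)C)CO | intermediate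
7 | (S)-lavandulyl iodide | C=C(C)[C@H](CC=C(C)C)CI | intermediate
8 | 2,6-dimethoxybenzoic acid | COc1cccc(OC)c1C(=O)O | starting material
9 | 1-Lav-2,6-dimethoxycyclohexa-2,5-diene-1-carboxylic acid | C=C(C)[C@H](CC=C(C)C)CC1(C(=O)O)C(OC)=CCC=C1OC | intermediate
10 | acid chloride of 9 | C=C(C)[C@H](CC=C(C)C)CC1(C(=O)Cl)C(OC)=CCC=C1OC | intermediate (not isolated)
11 | 2-diazo-1-(1-Lav-2,6-dimethoxycyclohexa-2,5-dien-1-yl)ethan-1-one | C=C(C)[C@H](CC=C(C)C)CC1(C(=O)C=[N+]=[N-])C(OC)=CCC=C1OC | intermediate
12 | methyl 2-(1-Lav-2,6-dimethoxycyclohexa-2,5-dien-1-yl)acetate | C=C(C)[C@H](CC=C(C)C)CC1(CC(=O)OC)C(OC)=CCC=C1OC | intermediate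
13 | methyl phenyl sulfone | CS(=O)(=O)c1ccccc1 | starting material
14 | 1-(1-Lav-2,6-dimethoxycyclohexa-2,5-dien-1-yl)-3-(phenylsulfonyl)propan-2-one | C=C(C)[C@H](CC=C(C)C)CC1(CC(=O)CS(=O)(=O)c2ccccc2)C(OC)=CCC=C1OC | intermediate
15 | 1-diazo-3-(1-Lav-2,6-dimethoxycyclohexa-2,5-dien-1-yl)-1-(phenylsulfonyl)propan-2-one (key precursor) | C=C(C)[C@H](CC=C(C)C)CC1(CC(=O)C(=[N+]=[N-])S(=O)(=O)c2ccccc2)C(OC)=CCC=C1OC | intermediate
16 | tricyclic methoxycyclopropane: C8 bonded to C9 and C1 on the face of C5 bearing the C6–C7 arm; OMe on C9 and C4, PhSO2 on C8, C7 ketone, Lav on C5 (5R) | C=C(C)[C@H](CC=C(C)C)C[C@@]12CC(=O)[C@@]3(S(=O)(=O)c4ccccc4)[C@@H](CC=C1OC)[C@@]23OC | intermediate (not isolated)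
17 | (1S,5R)-4-methoxy-5-Lav-8-(phenylsulfonyl)bicyclo[3.3.1]non-3-ene-7,9-dione, C8 epimers (key product) | C=C(C)[C@H](CC=C(C)C)C[C@@]12CC(=O)C(S(=O)(=O)c3ccccc3)[C@@H](CC=C1OC)C2=O | intermediate
18 | (1S,5R)-4-methoxy-8-methyl-5-Lav-8-(phenylsulfonyl)bicyclo[3.3.1]non-3-ene-7,9-dione, C8 epimers | C=C(C)[C@H](CC=C(C)C)C[C@@]12CC(=O)C(C)(S(=O)(=O)c3ccccc3)[C@@H](CC=C1OC)C2=O | intermediate
19 | (1R,5R)-4-methoxy-8,8-dimethyl-5-Lav-bicyclo[3.3.1]non-3-ene-7,9-dione | C=C(C)[C@H](CC=C(C)C)C[C@@]12CC(=O)C(C)(C)[C@@H](CC=C1OC)C2=O | intermediate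
20 | (1R,5R)-4-methoxy-8,8-dimethyl-5-Lav-9-oxobicyclo[3.3.1]nona-3,6-dien-7-yl trifluoromethanesulfonate | C=C(C)[C@H](CC=C(C)C)C[C@@]12C=C(OS(=O)(=O)C(F)(F)F)C(C)(C)[C@@H](CC=C1OC)C2=O | intermediate
21 | 3-hydroxy-3-methylbutan-2-one | CC(=O)C(C)(C)O | starting material
22 | 3-methyl-3-(triethylsilyloxy)butan-2-one | CC(=O)C(C)(C)O[Si](CC)(CC)CC | intermediate
23 | 1-[(1R,5R)-4-methoxy-8,8-dimethyl-5-Lav-9-oxobicyclo[3.3.1]nona-3,6-dien-7-yl]-3-methyl-3-(triethylsilyloxy)butan-2-one | C=C(C)[C@H](CC=C(C)C)C[C@@]12C=C(CC(=O)C(C)(C)O[Si](CC)(CC)CC)C(C)(C)[C@@H](CC=C1OC)C2=O | intermediate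
24 | (E)-1-[(1R,5R)-4-methoxy-8,8-dimethyl-5-Lav-9-oxobicyclo[3.3.1]non-3-en-7-ylidene]-3-methyl-3-(triethylsilyloxy)butan-2-one (acyl group cis to C6) | C=C(C)[C@H](CC=C(C)C)C[C@@]12C/C(=C\C(=O)C(C)(C)O[Si](CC)(CC)CC)C(C)(C)[C@@H](CC=C1OC)C2=O | intermediate (not isolated)
25 | 1-[(1R,5R,7S)-4-methoxy-8,8-dimethyl-5-Lav-9-oxobicyclo[3.3.1]non-3-en-7-yl]-3-methyl-3-(triethylsilyloxy)butan-2-one (chain endo) | C=C(C)[C@H](CC=C(C)C)C[C@@]12C[C@@H](CC(=O)C(C)(C)O[Si](CC)(CC)CC)C(C)(C)[C@@H](CC=C1OC)C2=O | intermediate
26 | (2S)-1-[(1R,5R,7S)-4-methoxy-8,8-dimethyl-5-Lav-9-oxobicyclo[3.3.1]non-3-en-7-yl]-3-methyl-3-(triethylsilyloxy)butan-2-ol | C=C(C)[C@H](CC=C(C)C)C[C@@]12C[C@@H](C[C@H](O)C(C)(C)O[Si](CC)(CC)CC)C(C)(C)[C@@H](CC=C1OC)C2=O | intermediate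
27 | (1R,5R,7S)-7-[(2S)-2,3-dihydroxy-3-methylbutyl]-4-methoxy-8,8-dimethyl-5-Lav-bicyclo[3.3.1]non-3-en-9-one | C=C(C)[C@H](CC=C(C)C)C[C@@]12C[C@@H](C[C@H](O)C(C)(C)O)C(C)(C)[C@@H](CC=C1OC)C2=O | intermediate (not isolated)
28 | (1R,5R,7S)-7-{[(4S)-5,5-dimethyl-2-oxo-1,3-dioxolan-4-yl]methyl}-4-methoxy-8,8-dimethyl-5-Lav-bicyclo[3.3.1]non-3-en-9-one | C=C(C)[C@H](CC=C(C)C)C[C@@]12C[C@@H](C[C@@H]3OC(=O)OC3(C)C)C(C)(C)[C@@H](CC=C1OC)C2=O | intermediate
29 | (1S,5R,7S)-7-{[(4S)-5,5-dimethyl-2-oxo-1,3-dioxolan-4-yl]methyl}-4-methoxy-8,8-dimethyl-5-Lav-bicyclo[3.3.1]non-3-ene-2,9-dione | C=C(C)[C@H](CC=C(C)C)C[C@@]12C[C@@H](C[C@@H]3OC(=O)OC3(C)C)C(C)(C)[C@@H](C(=O)C=C1OC)C2=O | intermediate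
30 | 3,4-dihydroxybenzoic acid | O=C(O)c1ccc(O)c(O)c1 | starting material
31 | tert-butyldimethylsilyl 3,4-bis(tert-butyldimethylsilyloxy)benzoate | CC(C)(C)[Si](C)(C)OC(=O)c1ccc(O[Si](C)(C)C(C)(C)C)c(O[Si](C)(C)C(C)(C)C)c1 | intermediate
32 | 3,4-bis(tert-butyldimethylsilyloxy)benzoyl chloride | O=C(Cl)c1ccc(O[Si](C)(C)C(C)(C)C)c(O[Si](C)(C)C(C)(C)C)c1 | intermediate
33 | (1R,5R,7S)-3-[3,4-bis(tert-butyldimethylsilyloxy)benzoyl]-7-{[(4S)-5,5-dimethyl-2-oxo-1,3-dioxolan-4-yl]methyl}-4-methoxy-8,8-dimethyl-5-Lav-bicyclo[3.3.1]non-3-ene-2,9-dione | C=C(C)[C@H](CC=C(C)C)C[C@@]12C[C@@H](C[C@@H]3OC(=O)OC3(C)C)C(C)(C)[C@@H](C(=O)C(C(=O)c3ccc(O[Si](C)(C)C(C)(C)C)c(O[Si](C)(C)C(C)(C)C)c3)=C1OC)C2=O | intermediate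
34 | (1R,5R,7S)-3-[3,4-bis(tert-butyldimethylsilyloxy)benzoyl]-7-{[(4S)-5,5-dimethyl-2-oxo-1,3-dioxolan-4-yl]methyl}-4-methoxy-8,8-dimethyl-1-(3-methylbut-2-en-1-yl)-5-Lav-bicyclo[3.3.1]non-3-ene-2,9-dione | C=C(C)[C@H](CC=C(C)C)C[C@@]12C[C@@H](C[C@@H]3OC(=O)OC3(C)C)C(C)(C)[C@@](CC=C(C)C)(C(=O)C(C(=O)c3ccc(O[Si](C)(C)C(C)(C)C)c(O[Si](C)(C)C(C)(C)C)c3)=C1OC)C2=O | intermediate
35 | (1R,5R,7S)-3-(3,4-dihydroxybenzoyl)-7-[(2S)-2,3-dihydroxy-3-methylbutyl]-4-hydroxy-8,8-dimethyl-1-(3-methylbut-2-en-1-yl)-5-Lav-bicyclo[3.3.1]non-3-ene-2,9-dione | C=C(C)[C@H](CC=C(C)C)C[C@@]12C[C@@H](C[C@H](O)C(C)(C)O)C(C)(C)[C@@](CC=C(C)C)(C(=O)C(C(=O)c3ccc(O)c(O)c3)=C1O)C2=O | target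

## Step count and least certain steps

Total: 24 steps. Longest linear sequence: 21 steps (steps 1–13, 15–19 and 22–24, from oxazolidinone 1). Steps 14, 20 and 21 are side branches.

**Step 10 (key step).** The catalyst may discriminate poorly between the two diastereotopic enol ethers. The carbene may also insert into C–H bonds of the lavandulyl chain or of the tether. The opening of the cyclopropane may be incomplete, or it may be accompanied by hydrolysis of the second enol ether if the medium turns acidic. Fallback: give up catalyst control and use the enantiopure lavandulyl centre as the resolving element. The route sets out from 15, which is cyclised with an achiral catalyst (Cu(acac)2 or Rh2(OAc)4, toluene) and hydrolysed in the same way. This should give 17 together with its (1R,5S)-diastereomer F1. The two are diastereomers and would be separated by chromatography or crystallisation, and the route is rejoined at 17 at the cost of about half the material.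

**Step 16.** Isomerisation to the conjugated enone may lag behind competing 1,2-hydrosilylation of the unconjugated ketone, and hydride delivery may lose facial selectivity if ring B reacts through a boat. Fallback: build the conjugated enone directly by carbonyl addition, which also bypasses steps 13–15. The route sets out from 19. The lithium acetylide of triethyl[(2-methylbut-3-yn-2-yl)oxy]silane F2 (from 2-methylbut-3-yn-2-ol and Et3SiCl) is added with CeCl3 to the C7 ketone, giving the tertiary propargylic alcohol F3. A Meyer–Schuster rearrangement of F3 (MoO2(acac)2, Ph3PAuCl, AgOTf, toluene, rt), in which only the free C7 hydroxyl can migrate, delivers 24 already conjugated. 24 is reduced at once with the copper hydride system to 25, where the route is rejoined. The price is that the acetylide must prefer C7 over C9.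

**Step 19.** Hydrogen abstraction may spread to the allylic positions of the lavandulyl chain, or the peroxyl radical may add to the enol ether instead of abstracting. Fallback: replace C–H oxidation by carbonyl chemistry. The route sets out from 28. Mild hydrolysis of the enol ether (PPTS, wet acetone) gives the 4,9-diketone F4. Dehydrogenation with IBX (DMSO, 70 °C) can occur only toward C2–C3 and gives enone F5. Tsuji-type oxidation of the enone (Na2PdCl4, t-BuOOH, AcOH/H2O) gives the 2,4,9-trione F6. O-Methylation with Me3SiCHN2 returns 29, where the route is rejoined. The 2-methoxy regioisomer F7 forms alongside and would be hydrolysed back to F6 and recycled.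

**Step 12.** Electron transfer may reach the C9 ketone, and the hindered tetrasubstituted enolate may be protonated or O-methylated instead of C-methylated. Fallback: separate reduction and alkylation. The route sets out from 18. SmI2 in THF/MeOH at −78 °C, which does not reduce isolated ketones, removes the sulfonyl group and gives the 8-methyl diketone F8. Thermodynamic silylation (Me3SiCl, NaI, Et3N, MeCN) gives the more substituted C7=C8 trimethylsilyl enol ether F9. Fluoride-induced methylation of F9 (benzyltrimethylammonium fluoride, MeI, THF) gives 19, where the route is rejoined.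

**Step 23.** Lithiation of the hindered bridgehead next to CMe2 may be slow enough for the base to attack the 3-aroyl enol ether, or the bridgehead anion may decompose before it is alkylated. Fallback: block C3 with silicon and acylate last. The route sets out from 29. LiTMP with Me3SiCl present silylates C3 and gives the 3-trimethylsilyl vinylogous ester F10. A second lithiation with LiTMP now takes place at C1, and prenyl bromide 4 gives the 1-prenyl-3-silyl compound F11. Bu4NF removes the silyl group to give the 1-prenyl vinylogous ester F12. Lithiation of F12 at C3 and acylation with 32, as in step 22, gives 34, where the route is rejoined.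

**Step 5.** Substitution at the β-branched iodide may be outrun by elimination or by protonation of the dianion, and a methoxy group may be lost by over-reduction. Fallback: form the lavandulyl–ring bond on the arene and introduce the carboxyl last. 1,3-Dimethoxybenzene is lithiated at C2 (n-BuLi) and alkylated with 7 (CuI cat.), giving 2-Lav-1,3-dimethoxybenzene F13. Birch reduction (Li, NH3, t-BuOH) gives 6-Lav-1,5-dimethoxycyclohexa-1,4-diene F14. Metalation of its doubly allylic C6–H (s-BuLi, THF/HMPA, −78 °C) and quenching with CO2 gives 9, where the route is rejoined.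

## Further compounds

F1 | step 10 | (1R,5S)-4-methoxy-5-Lav-8-(phenylsulfonyl)bicyclo[3.3.1]non-3-ene-7,9-dione (C1,C5-diastereomer of 17) | C=C(C)[C@H](CC=C(C)C)C[C@]12CC(=O)C(S(=O)(=O)c3ccccc3)[C@H](CC=C1OC)C2=O
F2 | step 16 | triethyl[(2-methylbut-3-yn-2-yl)oxy]silane | C#CC(C)(C)O[Si](CC)(CC)CC
F3 | step 16 | (1R,5R)-7-hydroxy-4-methoxy-8,8-dimethyl-7-[3-methyl-3-(triethylsilyloxy)but-1-yn-1-yl]-5-Lav-bicyclo[3.3.1]non-3-en-9-one | C=C(C)[C@H](CC=C(C)C)C[C@@]12CC(O)(C#CC(C)(C)O[Si](CC)(CC)CC)C(C)(C)[C@@H](CC=C1OC)C2=O
F4 | step 19 | (1R,5R,7S)-7-{[(4S)-5,5-dimethyl-2-oxo-1,3-dioxolan-4-yl]methyl}-8,8-dimethyl-5-Lav-bicyclo[3.3.1]nonane-4,9-dione | C=C(C)[C@H](CC=C(C)C)C[C@@]12C[C@@H](C[C@@H]3OC(=O)OC3(C)C)C(C)(C)[C@@H](CCC1=O)C2=O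
F5 | step 19 | (1R,5R,7S)-7-{[(4S)-5,5-dimethyl-2-oxo-1,3-dioxolan-4-yl]methyl}-8,8-dimethyl-5-Lav-bicyclo[3.3.1]non-2-ene-4,9-dione | C=C(C)[C@H](CC=C(C)C)C[C@@]12C[C@@H](C[C@@H]3OC(=O)OC3(C)C)C(C)(C)[C@@H](C=CC1=O)C2=O
F6 | step 19 | 7-{[(4S)-5,5-dimethyl-2-oxo-1,3-dioxolan-4-yl]methyl}-8,8-dimethyl-5-Lav-bicyclo[3.3.1]nonane-2,4,9-trione (C1, C5, C7 as in 29) | C=C(C)[C@H](CC=C(C)C)C[C@@]12C[C@@H](C[C@@H]3OC(=O)OC3(C)C)C(C)(C)[C@@H](C(=O)CC1=O)C2=O
F7 | step 19 | 2-methoxy regioisomer of 29 (2-methoxy-bicyclo[3.3.1]non-2-ene-4,9-dione) | C=C(C)[C@H](CC=C(C)C)C[C@@]12C[C@@H](C[C@@H]3OC(=O)OC3(C)C)C(C)(C)[C@@H](C(OC)=CC1=O)C2=O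
F8 | step 12 | (1R,5R)-4-methoxy-8-methyl-5-Lav-bicyclo[3.3.1]non-3-ene-7,9-dione (C8 epimers) | C=C(C)[C@H](CC=C(C)C)C[C@@]12CC(=O)C(C)[C@@H](CC=C1OC)C2=O
F9 | step 12 | 4-methoxy-8-methyl-5-Lav-7-(trimethylsilyloxy)bicyclo[3.3.1]nona-3,7-dien-9-one (C1, C5 as in 19) | C=C(C)[C@H](CC=C(C)C)C[C@@]12CC(O[Si](C)(C)C)=C(C)[C@@H](CC=C1OC)C2=O
F10 | step 23 | 3-trimethylsilyl derivative of 29 | C=C(C)[C@H](CC=C(C)C)C[C@@]12C[C@@H](C[C@@H]3OC(=O)OC3(C)C)C(C)(C)[C@@H](C(=O)C([Si](C)(C)C)=C1OC)C2=O
F11 | step 23 | 1-(3-methylbut-2-en-1-yl)-3-trimethylsilyl derivative of 29 | C=C(C)[C@H](CC=C(C)C)C[C@@]12C[C@@H](C[C@@H]3OC(=O)OC3(C)C)C(C)(C)[C@@](CC=C(C)C)(C(=O)C([Si](C)(C)C)=C1OC)C2=O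
F12 | step 23 | 1-(3-methylbut-2-en-1-yl) derivative of 29 | C=C(C)[C@H](CC=C(C)C)C[C@@]12C[C@@H](C[C@@H]3OC(=O)OC3(C)C)C(C)(C)[C@@](CC=C(C)C)(C(=O)C=C1OC)C2=O
F13 | step 5 | 2-Lav-1,3-dimethoxybenzene | C=C(C)[C@H](CC=C(C)C)Cc1c(OC)cccc1OC
F14 | step 5 | 6-Lav-1,5-dimethoxycyclohexa-1,4-diene | C=C(C)[C@H](CC=C(C)C)CC1C(OC)=CCC=C1OC
A1 | alternative 1 | methyl cyclooctane-2,4-dione-1-carboxylate bearing 1-prenyl, 5-Lav, 8,8-dimethyl and the acetonide-protected C7 chain | C=C(C)[C@H](CC=C(C)C)CC1C[C@@H](C[C@@H]2OC(C)(C)OC2(C)C)C(C)(C)[C@@](CC=C(C)C)(C(=O)CC1=O)C(=O)OC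
A2 | alternative 1 | bicyclic enolised trione with acetonide-protected diol | C=C(C)[C@H](CC=C(C)C)C[C@@]12C[C@@H](C[C@@H]3OC(C)(C)OC3(C)C)C(C)(C)[C@@](CC=C(C)C)(C(=O)C=C1O)C2=O
A3 | alternative 2 | cis-fused hydrindanol-dione (C9 carbinol bonded to C1, C5 and C6) | O[C@]12C[C@@H](C[C@@H]3OC(C)(C)OC3(C)C)C(C)(C)[C@@]1(CC=C(C)C)C(=O)CC(=O)C2
A4 | alternative 2 | bicyclic enolised trione with C5 bridgehead hydrogen | [C@@H]12C[C@@H](C[C@@H]3OC(C)(C)OC3(C)C)C(C)(C)[C@@](CC=C(C)C)(C(=O)C=C1O)C2=O
A5 | alternative 3 | cyclohexenedione with C5 acetic acid arm and C1 ynone chain | C=C(C)[C@H](CC=C(C)C)C[C@@]1(CC(=O)O)C(OC)=CC(=O)[C@](CC=C(C)C)(C(C)(C)C#CC(=O)C(C)(C)O[Si](CC)(CC)CC)C1=O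
A6 | alternative 3 | bicyclic vinylogous ester with exocyclic enone at C7 | C=C(C)[C@H](CC=C(C)C)C[C@@]12C/C(=C\C(=O)C(C)(C)O[Si](CC)(CC)CC)C(C)(C)[C@@](CC=C(C)C)(C(=O)C=C1OC)C2=O
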